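The C8 side chain is built and protected first, the benzene ring is then made around it in step 7, and the pyranone is attached last through a C6 formyl group that also directs the C5 de-ethylation.

Everything rests on disconnecting the benzene ring of the chromene (C4a–C8a) at C8–C8a and C6–C7 into a four-carbon vinylketene and a two-carbon ynol ether. The key step exploits the 1,3,5-trioxygenated pattern of this ring, in which C8 sits between oxygen-bearing C7 and C8a and para to C5–O: one thermal benzannulation of 3-ethoxycyclobutenone with an L-isoleucine-derived siloxyalkyne builds the ring with the three oxygens already distinguished (free OH at C8a, the future O1; OTIPS at C7; OEt at C5). The alkyne carries the side chain as a TBS-protected carbinol, so the sec-butyl stereocentre is not enolisable until a late neutral oxidation.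

Key step: step 7

Remark: the silyloxy-bearing carbinol carbon is drawn (S) throughout, but it becomes the C8 ketone carbon in step 12, so its configuration (and any epimerisation next to the aldehyde in steps 4–5) does not affect the target; only the sec-butyl centre from C3 of L-isoleucine must be preserved.

**Route**

Step 1
Reactants: 1 L-isoleucine
Product: 2 (2S,3S)-2-hydroxy-3-methylpentanoic acid
Conditions: NaNO2, 1 M aq. H2SO4, 0 °C to rt
Reagents that add atoms: water, O
Why: Diazotisation of the α-amino acid with neighbouring-group participation by the carboxylate (double inversion) should replace NH2 by OH with overall retention, and the sec-butyl centre is not involved.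

Step 2
Reactants: 2 (2S,3S)-2-hydroxy-3-methylpentanoic acid
Product: 3 methyl (2S,3S)-2-hydroxy-3-methylpentanoate
Conditions: MeOH, H2SO4 (cat.), reflux
Reagents that add atoms: methanol, CO
Why: Fischer esterification is an acid-catalysed acyl substitution that touches neither stereocentre.

Step 3
Reactants: 3 methyl (2S,3S)-2-hydroxy-3-methylpentanoate
Product: 4 methyl (2S,3S)-2-(tert-butyldimethylsilyloxy)-3-methylpentanoate
Conditions: TBSCl, imidazole, DMAP (cat.), DMF, rt
Reagents that add atoms: tert-butyldimethylsilyl chloride, CC(C)(C)[Si](C)(C)Cl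
Why: Standard Corey silylation of a secondary alcohol, giving an ether that survives hydride, organolithium and thermal steps.

Step 4
Reactants: 4 methyl (2S,3S)-2-(tert-butyldimethylsilyloxy)-3-methylpentanoate
Product: 5 (2S,3S)-2-(tert-butyldimethylsilyloxy)-3-methylpentanal
Conditions: DIBAL-H (1.1 equiv), CH2Cl2, −78 °C; Rochelle salt work-up
Reagents that add atoms: none
Why: Partial ester reduction with DIBAL-H, in which the α-silyloxy group stabilises the aluminium hemiacetal at −78 °C so that the aldehyde is released only on work-up.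

Step 5
Reactants: 5 (2S,3S)-2-(tert-butyldimethylsilyloxy)-3-methylpentanal
Product: 6 (3S,4S)-3-(tert-butyldimethylsilyloxy)-4-methylhex-1-yne
Conditions: dimethyl (1-diazo-2-oxopropyl)phosphonate, K2CO3, MeOH, 0 °C to rt
Reagents that add atoms: dimethyl (1-diazo-2-oxopropyl)phosphonate, COP(=O)(OC)C(=[N+]=[N-])C(C)=O
Why: Seyferth–Gilbert homologation in the Ohira–Bestmann version should convert the aldehyde into the terminal alkyne with one added carbon under mild carbonate conditions that cannot affect the non-acidic sec-butyl centre.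

Step 6
Reactants: 6 (3S,4S)-3-(tert-butyldimethylsilyloxy)-4-methylhex-1-yne
Product: 9 (3S,4S)-3-(tert-butyldimethylsilyloxy)-4-methyl-1-(triisopropylsilyloxy)hex-1-yne, via lithium acetylide 7 (not isolated), via lithium ynolate 8 (not isolated)
Conditions: n-BuLi, THF, −78 °C; LiOOt-Bu (from t-BuOOH + LiHMDS), −78 to 0 °C; TIPSOTf, −78 °C
Reagents that add atoms: tert-butyl hydroperoxide, CC(C)(C)OO; triisopropylsilyl trifluoromethanesulfonate, CC(C)[Si](C(C)C)(C(C)C)OS(=O)(=O)C(F)(F)F
Why: Julia-type electrophilic oxygenation of acetylide 7 by lithium tert-butyl peroxide should give ynolate 8, which the hard silyl triflate traps on oxygen to give the bulky, isolable TIPS ynol ether.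

Step 7
Reactants: 9 (3S,4S)-3-(tert-butyldimethylsilyloxy)-4-methyl-1-(triisopropylsilyloxy)hex-1-yne; 10 3-ethoxycyclobut-2-en-1-one
Product: 15 2-[(1S,2S)-1-(tert-butyldimethylsilyloxy)-2-methylbutyl]-5-ethoxy-3-(triisopropylsilyloxy)phenol, via vinylketene 11 (not isolated), via vinylcyclobutenone 12 (not isolated), via dienylketene 13 (not isolated), via cyclohexadienone 14 (not isolated)
Conditions: toluene (0.1 M), 80 to 110 °C, 10 (1.3 equiv) added slowly
Reagents that add atoms: none
Why: On heating, 10 undergoes conrotatory 4π ring opening to ethoxy(vinyl)ketene 11; the electron-rich β-carbon of ynol ether 9 adds to the ketene carbonyl carbon in a polarised [2+2] cycloaddition (forming C8–C8a and C6–C7) to give vinylcyclobutenone 12, which opens (4π) to dienylketene 13. The benzene ring is then closed by thermal disrotatory 6π electrocyclisation of 13 to dienone 14, which restores the C8a–C4a bond of the original four-carbon unit, and enolisation gives phenol 15. This is the cyclobutenone–alkynyl ether benzannulation (Danheiser type), known with TIPS ynol ethers to give resorcinol monosilyl ethers. No stereocentre is formed or touched: the side-chain centres are never adjacent to a carbonyl and the C4 centre of 12 is transient. The step needs one regiochemistry (side chain ortho to the new OH, OTIPS on its other side, OEt para), and the oxygen donor on the alkyne secures it by making the alkyl-bearing carbon the nucleophile toward the ketene C=O. Slow addition of 10 keeps 11 dilute so that it is captured by the hindered alkyne before it can dimerise or acylate 15.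

Step 8
Reactants: 15 2-[(1S,2S)-1-(tert-butyldimethylsilyloxy)-2-methylbutyl]-5-ethoxy-3-(triisopropylsilyloxy)phenol; 16 3-methylbut-2-enal
Product: 18 8-[(1S,2S)-1-(tert-butyldimethylsilyloxy)-2-methylbutyl]-5-ethoxy-2,2-dimethyl-7-(triisopropylsilyloxy)-2H-chromene, via quinone methide 17 (not isolated)
Conditions: ethylenediammonium diacetate (20 mol %), toluene, 110 °C
Reagents that add atoms: none
Why: Amine-salt-catalysed chromene annulation (aldol-type C-alkylation at the ortho carbon, dehydration to quinone methide 17, oxa-6π electrocyclisation) can give only one ring because the single free OH has a single open ortho position (C4a).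

Step 9
Reactants: 18 8-[(1S,2S)-1-(tert-butyldimethylsilyloxy)-2-methylbutyl]-5-ethoxy-2,2-dimethyl-7-(triisopropylsilyloxy)-2H-chromene
Product: 19 8-[(1S,2S)-1-(tert-butyldimethylsilyloxy)-2-methylbutyl]-5-ethoxy-2,2-dimethyl-2H-chromen-7-ol
Conditions: TBAF (1.05 equiv), THF, 0 °C
Reagents that add atoms: none
Why: Fluoride-mediated desilylation cleaves the aryl Si–O bond (phenoxide leaving group) much faster than the hindered secondary alkyl TBS ether, so one equivalent at 0 °C should unmask only the C7 phenol.

Step 10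
Reactants: 19 8-[(1S,2S)-1-(tert-butyldimethylsilyloxy)-2-methylbutyl]-5-ethoxy-2,2-dimethyl-2H-chromen-7-ol
Product: 21 8-[(1S,2S)-1-(tert-butyldimethylsilyloxy)-2-methylbutyl]-5-ethoxy-7-hydroxy-2,2-dimethyl-2H-chromene-6-carbaldehyde, via hydroxymethylphenol 20 (not isolated)
Conditions: MgCl2, Et3N, (CH2O)n, THF, reflux; aq. NH4Cl
Reagents that add atoms: paraformaldehyde (as formaldehyde), C=O
Why: In the magnesium-mediated ortho-formylation of phenols (Casnati–Skattebøl) the magnesium phenoxide delivers formaldehyde to its only free ortho carbon (C6) and a second formaldehyde oxidises 20 by hydride transfer, while the stereocentre still sits next to a carbinol and cannot enolise.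

Step 11
Reactants: 21 8-[(1S,2S)-1-(tert-butyldimethylsilyloxy)-2-methylbutyl]-5-ethoxy-7-hydroxy-2,2-dimethyl-2H-chromene-6-carbaldehyde
Product: 22 5-ethoxy-7-hydroxy-8-[(1S,2S)-1-hydroxy-2-methylbutyl]-2,2-dimethyl-2H-chromene-6-carbaldehyde
Conditions: TBAF (3 equiv), THF, rt to 45 °C
Reagents that add atoms: none
Why: Fluoride desilylation of the secondary TBS ether with excess reagent is safe here because the aldehyde is non-enolisable and the stereocentre is still flanked by a carbinol.

Step 12
Reactants: 22 5-ethoxy-7-hydroxy-8-[(1S,2S)-1-hydroxy-2-methylbutyl]-2,2-dimethyl-2H-chromene-6-carbaldehyde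
Product: 23 5-ethoxy-7-hydroxy-2,2-dimethyl-8-[(2S)-2-methylbutanoyl]-2H-chromene-6-carbaldehyde
Conditions: activated MnO2 (excess), CH2Cl2, rt
Reagents that add atoms: none
Why: Benzylic alcohol oxidation with activated MnO2 is neutral and chemoselective for the electron-rich secondary benzylic carbinol over the hydrogen-bonded phenol, aldehyde and chromene, so the α-centre, enolisable only from here on, meets neither acid nor base.

Step 13
Reactants: 23 5-ethoxy-7-hydroxy-2,2-dimethyl-8-[(2S)-2-methylbutanoyl]-2H-chromene-6-carbaldehyde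
Product: 24 5,7-dihydroxy-2,2-dimethyl-8-[(2S)-2-methylbutanoyl]-2H-chromene-6-carbaldehyde
Conditions: BCl3 (3 equiv), CH2Cl2, −78 to 0 °C; then ice-water
Reagents that add atoms: none
Why: Chelation-directed ether cleavage, in which boron bridges the C6 formyl oxygen and the C5 ether oxygen and chloride removes the ethyl group, is selective for alkoxy groups ortho to a carbonyl and is run cold to spare the pyran ring and the α-centre.

Step 14
Reactants: 25 pentan-3-one
Product: 26 3-(trimethylsilyloxy)pent-2-ene (E/Z mixture, both usable)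
Conditions: TMSCl, Et3N, DMF, 80 °C
Reagents that add atoms: chlorotrimethylsilane, C[Si](C)(C)Cl
Why: Thermodynamic silyl enol ether formation (House conditions) on a symmetrical ketone has no regiochemical issue.

Step 15
Reactants: 26 3-(trimethylsilyloxy)pent-2-ene
Product: 27 6-ethyl-4-hydroxy-5-methyl-2H-pyran-2-one
Conditions: malonyl dichloride, Et2O, −78 °C to rt
Reagents that add atoms: malonyl dichloride, O=C(Cl)CC(=O)Cl
Why: C-acylation of the silyl enol ether by one acid chloride followed by enol O-acylation by the other (malonyl dichloride pyranone synthesis) should deliver the 4-hydroxy-2-pyranone with ethyl at C6 and methyl at C5.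

Step 16
Reactants: 24 5,7-dihydroxy-2,2-dimethyl-8-[(2S)-2-methylbutanoyl]-2H-chromene-6-carbaldehyde; 27 6-ethyl-4-hydroxy-5-methyl-2H-pyran-2-one
Product: 29 6-ethyl-3-({5,7-dihydroxy-2,2-dimethyl-8-[(2S)-2-methylbutanoyl]-2H-chromen-6-yl}methyl)-4-hydroxy-5-methyl-2H-pyran-2-one, via alkylidene pyrandione 28 (not isolated)
Conditions: Hantzsch ester (1.2 equiv), L-proline (20 mol %), CH2Cl2–EtOH, rt
Reagents that add atoms: none
Why: Organocatalytic three-component reductive alkylation, i.e. proline-catalysed Knoevenagel condensation of pyranone C3 with the aldehyde to 28 and conjugate hydride transfer from the Hantzsch ester, should form the methylene bridge under near-neutral conditions that leave ketone, lactone, chromene and the α-centre untouched.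

**Compound list**

1 | L-isoleucine, (2S,3S)-2-amino-3-methylpentanoic acid | CC[C@H](C)[C@H](N)C(=O)O | starting material
2 | (2S,3S)-2-hydroxy-3-methylpentanoic acid | CC[C@H](C)[C@H](O)C(=O)O | intermediate
3 | methyl (2S,3S)-2-hydroxy-3-methylpentanoate | CC[C@H](C)[C@H](O)C(=O)OC | intermediate
4 | methyl (2S,3S)-2-(tert-butyldimethylsilyloxy)-3-methylpentanoate | CC[C@H](C)[C@H](O[Si](C)(C)C(C)(C)C)C(=O)OC | intermediate
5 | (2S,3S)-2-(tert-butyldimethylsilyloxy)-3-methylpentanal | CC[C@H](C)[C@H](O[Si](C)(C)C(C)(C)C)C=O | intermediate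
6 | (3S,4S)-3-(tert-butyldimethylsilyloxy)-4-methylhex-1-yne | CC[C@H](C)[C@H](O[Si](C)(C)C(C)(C)C)C#C | intermediate
7 | lithium acetylide of 6 | CC[C@H](C)[C@H](O[Si](C)(C)C(C)(C)C)C#C[Li] | intermediate
8 | lithium (3S,4S)-3-(tert-butyldimethylsilyloxy)-4-methylhex-1-yn-1-olate | CC[C@H](C)[C@H](O[Si](C)(C)C(C)(C)C)C#C[O-].[Li+] | intermediate
9 | (3S,4S)-3-(tert-butyldimethylsilyloxy)-4-methyl-1-(triisopropylsilyloxy)hex-1-yne | CC[C@H](C)[C@H](O[Si](C)(C)C(C)(C)C)C#CO[Si](C(C)C)(C(C)C)C(C)C | intermediate
10 | 3-ethoxycyclobut-2-en-1-one | CCOC1=CC(=O)C1 | starting material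
11 | 3-ethoxybuta-1,3-dien-1-one (vinylketene) | CCOC(=C)C=C=O | intermediate
12 | 4-(1-ethoxyethenyl)-2-[(1S,2S)-1-(tert-butyldimethylsilyloxy)-2-methylbutyl]-3-(triisopropylsilyloxy)cyclobut-2-en-1-one (C4 epimers) | CC[C@H](C)[C@H](O[Si](C)(C)C(C)(C)C)C1=C(O[Si](C(C)C)(C(C)C)C(C)C)C(C(=C)OCC)C1=O | intermediate
13 | 2-[(1S,2S)-1-(tert-butyldimethylsilyloxy)-2-methylbutyl]-5-ethoxy-3-(triisopropylsilyloxy)hexa-1,3,5-trien-1-one (dienylketene, ketene carbon and ethoxyvinyl group cis) | CC[C@H](C)[C@H](O[Si](C)(C)C(C)(C)C)C(=C=O)C(O[Si](C(C)C)(C(C)C)C(C)C)=CC(=C)OCC | intermediate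
14 | 2-[(1S,2S)-1-(tert-butyldimethylsilyloxy)-2-methylbutyl]-5-ethoxy-3-(triisopropylsilyloxy)cyclohexa-2,4-dien-1-one | CC[C@H](C)[C@H](O[Si](C)(C)C(C)(C)C)C1=C(O[Si](C(C)C)(C(C)C)C(C)C)C=C(OCC)CC1=O | intermediate
15 | 2-[(1S,2S)-1-(tert-butyldimethylsilyloxy)-2-methylbutyl]-5-ethoxy-3-(triisopropylsilyloxy)phenol | CC[C@H](C)[C@H](O[Si](C)(C)C(C)(C)C)c1c(O)cc(OCC)cc1O[Si](C(C)C)(C(C)C)C(C)C | intermediate
16 | 3-methylbut-2-enal | CC(C)=CC=O | starting material
17 | 2-[(1S,2S)-1-(tert-butyldimethylsilyloxy)-2-methylbutyl]-5-ethoxy-6-(3-methylbut-2-en-1-ylidene)-3-(triisopropylsilyloxy)cyclohexa-2,4-dien-1-one (o-quinone methide, exocyclic geometry not defined) | CC[C@H](C)[C@H](O[Si](C)(C)C(C)(C)C)C1=C(O[Si](C(C)C)(C(C)C)C(C)C)C=C(OCC)C(=CC=C(C)C)C1=O | intermediate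
18 | 8-[(1S,2S)-1-(tert-butyldimethylsilyloxy)-2-methylbutyl]-5-ethoxy-2,2-dimethyl-7-(triisopropylsilyloxy)-2H-chromene | CC[C@H](C)[C@H](O[Si](C)(C)C(C)(C)C)c1c(O[Si](C(C)C)(C(C)C)C(C)C)cc(OCC)c2C=CC(C)(C)Oc12 | intermediate
19 | 8-[(1S,2S)-1-(tert-butyldimethylsilyloxy)-2-methylbutyl]-5-ethoxy-2,2-dimethyl-2H-chromen-7-ol | CC[C@H](C)[C@H](O[Si](C)(C)C(C)(C)C)c1c(O)cc(OCC)c2C=CC(C)(C)Oc12 | intermediate
20 | 8-[(1S,2S)-1-(tert-butyldimethylsilyloxy)-2-methylbutyl]-5-ethoxy-6-(hydroxymethyl)-2,2-dimethyl-2H-chromen-7-ol | CC[C@H](C)[C@H](O[Si](C)(C)C(C)(C)C)c1c(O)c(CO)c(OCC)c2C=CC(C)(C)Oc12 | intermediate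
21 | 8-[(1S,2S)-1-(tert-butyldimethylsilyloxy)-2-methylbutyl]-5-ethoxy-7-hydroxy-2,2-dimethyl-2H-chromene-6-carbaldehyde | CC[C@H](C)[C@H](O[Si](C)(C)C(C)(C)C)c1c(O)c(C=O)c(OCC)c2C=CC(C)(C)Oc12 | intermediate
22 | 5-ethoxy-7-hydroxy-8-[(1S,2S)-1-hydroxy-2-methylbutyl]-2,2-dimethyl-2H-chromene-6-carbaldehyde | CC[C@H](C)[C@H](O)c1c(O)c(C=O)c(OCC)c2C=CC(C)(C)Oc12 | intermediate
23 | 5-ethoxy-7-hydroxy-2,2-dimethyl-8-[(2S)-2-methylbutanoyl]-2H-chromene-6-carbaldehyde | CC[C@H](C)C(=O)c1c(O)c(C=O)c(OCC)c2C=CC(C)(C)Oc12 | intermediate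
24 | 5,7-dihydroxy-2,2-dimethyl-8-[(2S)-2-methylbutanoyl]-2H-chromene-6-carbaldehyde | CC[C@H](C)C(=O)c1c(O)c(C=O)c(O)c2C=CC(C)(C)Oc12 | intermediate
25 | pentan-3-one | CCC(=O)CC | starting material
26 | 3-(trimethylsilyloxy)pent-2-ene (E/Z mixture) | CC=C(CC)O[Si](C)(C)C | intermediate
27 | 6-ethyl-4-hydroxy-5-methyl-2H-pyran-2-one | CCc1oc(=O)cc(O)c1C | intermediate
28 | 3-({5,7-dihydroxy-2,2-dimethyl-8-[(2S)-2-methylbutanoyl]-2H-chromen-6-yl}methylidene)-6-ethyl-5-methyl-2H-pyran-2,4(3H)-dione (alkene geometry not defined) | CCC1=C(C)C(=O)C(=Cc2c(O)c3C=CC(C)(C)Oc3c(C(=O)[C@@H](C)CC)c2O)C(=O)O1 | intermediate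
29 | 6-ethyl-3-({5,7-dihydroxy-2,2-dimethyl-8-[(2S)-2-methylbutanoyl]-2H-chromen-6-yl}methyl)-4-hydroxy-5-methyl-2H-pyran-2-one (CNP0212387.1) | CCc1oc(=O)c(Cc2c(O)c3c(c(C(=O)[C@@H](C)CC)c2O)OC(C)(C)C=C3)c(O)c1C | target

**Step count and risks**

Total step count: 16.
Longest linear sequence: 14 steps (steps 1–13 and 16, from L-isoleucine); steps 14–15 are the two-step pyranone branch.

Steps most likely to fail:

Step 7. The ring opening of the vinylogous-ester cyclobutenone may need temperatures at which the ketene dimerises or acylates the freshly formed phenol faster than it undergoes [2+2] addition to the branched, inductively deactivated ynol ether. The fallback sets out from 9 and comes back at 15; it generates the same ketene 11 at room temperature by photochemical Wolff rearrangement, so ketene formation no longer depends on heat. α-Lithiated ethyl vinyl ether (t-BuLi, THF) is acylated with N-methoxy-N-methylacetamide to give 3-ethoxybut-3-en-2-one F1. Detrifluoroacetylative diazo transfer (LiHMDS, 2,2,2-trifluoroethyl trifluoroacetate; then MsN3, Et3N, aq. MeCN) converts it into 1-diazo-3-ethoxybut-3-en-2-one F2. Irradiation of F2 (300 nm) with 9 in CH2Cl2 at rt, followed by warming to 80 °C to complete the 4π/6π sequence through 12–14, should give 15.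

Step 13. The boron Lewis acid and the HCl it releases may hydrochlorinate or open the 2,2-dimethylpyran ring, or displacement at the primary ethyl group may be slow enough that prolonged exposure erodes the α-stereocentre. The fallback sets out from 21 and comes back at 24; it moves the dealkylation ahead of ketone formation and replaces the boron halide by iodide displacement inside a magnesium chelate. Treatment of 21 with MgI2·OEt2 in toluene–ether at 60–80 °C (chelate between the C6 formyl and C5 ether oxygens, SN2 removal of ethyl) should give 8-[(1S,2S)-1-(tert-butyldimethylsilyloxy)-2-methylbutyl]-5,7-dihydroxy-2,2-dimethyl-2H-chromene-6-carbaldehyde F3. TBAF in THF then gives 5,7-dihydroxy-8-[(1S,2S)-1-hydroxy-2-methylbutyl]-2,2-dimethyl-2H-chromene-6-carbaldehyde F4, and activated MnO2 in CH2Cl2 oxidises the benzylic carbinol to give 24.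

Step 16. Condensation at the hindered, doubly hydrogen-bonded aldehyde may be slow, so that over-reduction at C6 to a methyl group or lactone exchange in the unreduced adduct competes with the wanted conjugate reduction. The fallback sets out from 24 and comes back at 29; it reverses the order of events by fixing the benzylic carbon as a Mannich base and forming the C–C bond by Michael addition. Reductive amination of 24 (Me2NH·HCl, NaBH(OAc)3, 1,2-dichloroethane) should give 1-{6-[(dimethylamino)methyl]-5,7-dihydroxy-2,2-dimethyl-2H-chromen-8-yl}-(2S)-2-methylbutan-1-one F5. Heating F5 with 27 in dioxane at 90 °C expels dimethylamine to give the 6-methylene quinone methide F6 (not isolated), which the pyranone C3 traps to give 29.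

Further compounds
F1 | step 7 | 3-ethoxybut-3-en-2-one | CCOC(=C)C(C)=O
F2 | step 7 | 1-diazo-3-ethoxybut-3-en-2-one | CCOC(=C)C(=O)C=[N+]=[N-]
F3 | step 13 | 8-[(1S,2S)-1-(tert-butyldimethylsilyloxy)-2-methylbutyl]-5,7-dihydroxy-2,2-dimethyl-2H-chromene-6-carbaldehyde | CC[C@H](C)[C@H](O[Si](C)(C)C(C)(C)C)c1c(O)c(C=O)c(O)c2C=CC(C)(C)Oc12
F4 | step 13 | 5,7-dihydroxy-8-[(1S,2S)-1-hydroxy-2-methylbutyl]-2,2-dimethyl-2H-chromene-6-carbaldehyde | CC[C@H](C)[C@H](O)c1c(O)c(C=O)c(O)c2C=CC(C)(C)Oc12
F5 | step 16 | 1-{6-[(dimethylamino)methyl]-5,7-dihydroxy-2,2-dimethyl-2H-chromen-8-yl}-(2S)-2-methylbutan-1-one | CC[C@H](C)C(=O)c1c(O)c(CN(C)C)c(O)c2C=CC(C)(C)Oc12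
F6 | step 16 | 5-hydroxy-2,2-dimethyl-6-methylidene-8-[(2S)-2-methylbutanoyl]-2H-chromen-7(6H)-one (quinone methide) | C=C1C(O)=C2C=CC(C)(C)OC2=C(C(=O)[C@@H](C)CC)C1=O
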